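The run lasts 12 s, so I ask how many turnovers one electrophile gets in that time.

    nucleophile + acid set free ⇌ protonated nucleophile, settled at all times (K1 = 2100 /M)
    electrophile + protic impurity → quenched substrate (k2 = 22 /M/s)
    2 electrophile → homo dimer (k3 = 0.51 /M/s)
    electrophile + nucleophile → acid set free + product (k4 = 1.1 /M/s)

| setting | autumn | dawn | spring |
|---|---|---|---|
| electrophile | 0.050 M | 0.050 M | 0.050 M |
| nucleophile | 2.00 equiv | 3.00 equiv | 4.50 equiv |
| protic impurity | 5.00 mM | 5.00 mM | 5.00 mM |
| time | 12 s | 12 s | 12 s |

- in percentages every species weighs as the electrophile in it: one homo dimer counts as two
- a doubled species enters its step squared and goes two at a time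
- run time (autumn): 12 s

- part of the electrophile that has reacted at the end, autumn
- part of the electrophile that has reacted at the end, dawn
- part of the electrophile that has reacted at the end, spring
- what raising the equivalents of nucleophile from its lowest to its highest value here does to the part of the electrophile that has reacted (changes below 5 percentage points count as none) (no change / it rises / it falls)

I draw the [electrophile] curve of autumn. At the start the nucleophile takes it at 0.110 /s per electrophile, the protic impurity at 0.110 /s and dimerisation at 0.0510 /s. The first knee comes early, because the protic impurity has a half-life of 0.630 s, far shorter than the run. So I book its whole charge at once, which leaves 0.0450 M of electrophile.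

 Because 210 is far above one, the acid set free binds a nucleophile, so each product costs two nucleophile. The charge 0.100 M still exceeds 0.0900 M, so by this count the nucleophile outlasts the electrophile.

My measure is the turnover count: the run time multiplied by the sum of the coupling and dimerisation rates per electrophile, taken at mean concentrations. What stays is the electrophile after the knee times e to the minus that count.

First count, at start values: 1.87; [electrophile] ends near 0.00693 M

Coupling's share: 70.6%; [nucleophile] ends near 0.0463 M

Second count, at the means: 1.28; autumn reacted 75.1%

Dawn: first count 2.53; [nucleophile] ends near 0.0852 M; second count 1.85; reacted 85.8%

Spring: first count 3.52; [nucleophile] ends near 0.151 M; second count 2.77; reacted 94.3%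

The forecast gives 73%, 82% and 91%, with the trend it rises, since “more equivalents keep more free nucleophile available”.

The simulation gives 73.7%, 83.6% and 92.6%; from the lowest to the highest nucleophile the reacted part changes thus: it rises, by 19 percentage points.

Autumn is not at rest at 12 s: 26% of the electrophile still stands, where my 1.28 turnovers left 24.9%. At 120 s the reacted part reads 99.7%, product has moved from 47.3% to 70.2%, and homo dimer from 16.4% to 19.5%. Counting those extra 108 s by coupling alone, at the free nucleophile of that late reading, 30.4% of charge, adds 3.61 turnovers, which leaves 0.712%; the flask reads 0.339%. Dawn, counted the same way, adds 8.71 turnovers, and it reads >99.9% reacted, with product at 76.9%.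

(The constants belong to no real substance; no experiment stands behind them.)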